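**Plan**

- The retrosynthesis first removes the two phenol silyl ethers and the C7–O orsellinate ester, then cuts the side-chain C=C bond (cross-metathesis, leaving a C3 vinyl group).
- The feature that allows the main cut is that, in the 6H-isochromene-6,8(7H)-dione, the C8 ketone sits next to the C7 tertiary carbinol inside the carbocycle. This is an acyloin, so C7–C8 opens to a C8 aldehyde on C8a of a 4H-pyran and a C6/C7 1,2-diketone on the exocyclic C5.
- That keto-aldehyde is cut at C4a=C5 (Meyer-Schuster rearrangement of an alkynyl carbinol from a 4-pyranone and but-3-yn-2-ol), at C8a–C8 (Stille hydroxymethylation of an enol triflate) and at the vinyl group (Wittig), which leads back to chlorokojic acid.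
- Forward, the pyran ring is present from the first compound, the carbocycle closes in the benzoin step, the side chain is completed next, and the aromatic ring arrives with orsellinic acid in the esterification.
- C7 (S) is the only stereocentre. It is set by the chiral triazolylidene in the ring closure of an achiral precursor and is quaternary afterwards. The side-chain E geometry comes from the cross-metathesis.

Key step: step 7

Remarks on the chemistry: isochromene numbering is used for the core (C1 the O–CH, O2, C3 with the side chain, C4a/C8a the fusion carbons, C6/C8 the ketones, C7 the carbinol). Chlorokojic acid, (tributylstannyl)methanol, orsellinic acid and both antipodes of the aminoindanol triazolium salt are taken as commercial. Compounds 9 and 10 are drawn Z at the exocyclic push-pull double bond; the two geometric isomers are expected to interconvert, so this geometry is not controlled. The C7 descriptor of the target SMILES is S (O > C8 > C6 > CH3).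

**Step 1**
Reactants: 1 chlorokojic acid, 2-(chloromethyl)-5-hydroxy-4H-pyran-4-one
Product: 2 6-(chloromethyl)-4-oxo-4H-pyran-3-yl trifluoromethanesulfonate
Conditions: Tf2O, pyridine, CH2Cl2, −20 → 0 °C
Reagents that add atoms: trifluoromethanesulfonic anhydride, O=S(=O)(OS(=O)(=O)C(F)(F)F)C(F)(F)F
Why: The acidic enolic 5-hydroxyl is the only nucleophilic site and is sulfonylated under standard O-triflation conditions, giving the enol triflate that later carries C8 and meanwhile masks the enol during the Wittig step.

**Step 2**
Reactants: 2 6-(chloromethyl)-4-oxo-4H-pyran-3-yl trifluoromethanesulfonate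
Product: 3 {[4-oxo-5-(trifluoromethanesulfonyloxy)-4H-pyran-2-yl]methyl}triphenylphosphonium chloride
Conditions: PPh3, toluene, 80 °C
Reagents that add atoms: triphenylphosphine, c1ccc(cc1)P(c1ccccc1)c1ccccc1
Why: SN2 displacement of the activated primary (allylic, vinylogous α-keto) chloride by the phosphine gives the phosphonium salt, which should precipitate from toluene (phosphonium salt formation).

**Step 3**
Reactants: 3 {[4-oxo-5-(trifluoromethanesulfonyloxy)-4H-pyran-2-yl]methyl}triphenylphosphonium chloride
Product: 5 6-ethenyl-4-oxo-4H-pyran-3-yl trifluoromethanesulfonate, via phosphonium ylide 4 (not isolated)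
Conditions: 37% aq. CH2O, K2CO3, CH2Cl2/H2O, 0 °C → rt
Reagents that add atoms: formaldehyde, C=O
Why: The ylide is stabilised by the pyranone as a vinylogous acyl group, so carbonate suffices to form it, and formaldehyde methylenates it (Wittig olefination) with no alkene geometry at stake, while the triflate prevents the base-mediated ring hydroxymethylation that a free 5-hydroxypyranone would undergo.

**Step 4**
Reactants: 5 6-ethenyl-4-oxo-4H-pyran-3-yl trifluoromethanesulfonate
Product: 6 2-ethenyl-5-(hydroxymethyl)-4H-pyran-4-one
Conditions: Bu3SnCH2OH, Pd(PPh3)4 (5 mol %), LiCl, 1,4-dioxane, 90 °C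
Reagents that add atoms: (tributylstannyl)methanol, CCCC[Sn](CO)(CCCC)CCCC
Why: Zerovalent palladium inserts into the electron-poor enol triflate, the hydroxymethyl group is transferred from tin and reductive elimination follows (Stille cross-coupling, hydroxymethylation variant), which puts the future C8 on C8a at the alcohol level so that C1 is not yet a doubly activated acceptor.

**Step 5**
Reactants: 6 2-ethenyl-5-(hydroxymethyl)-4H-pyran-4-one; 7 but-3-yn-2-ol (racemic)
Product: 9 (1Z)-1-[2-ethenyl-5-(hydroxymethyl)-4H-pyran-4-ylidene]-3-hydroxybutan-2-one, via alkynyl carbinol 8 (not isolated)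
Conditions: 6, LiN(SiMe3)2 (1 equiv), THF, −78 °C; add to 7 (3 equiv)/n-BuLi (6 equiv), THF, −78 → 0 °C; then 1 M aq. H2SO4, 0 °C → rt
Reagents that add atoms: water, O
Why: The hard lithium acetylide adds 1,2 to the pyranone carbonyl, and in acid the bis-allylic propargylic carbinol ionises to a 4-alkynylpyrylium ion whose remote alkyne carbon takes up water, the allenol then tautomerising to the push-pull enone (Meyer-Schuster rearrangement, as known for 9-alkynylxanthen-9-ols and 4-alkynylpyrylium salts), which forms C4a=C5 and places the C6 ketone and the C7 carbinol in one operation.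

**Step 6**
Reactants: 9 (1Z)-1-[2-ethenyl-5-(hydroxymethyl)-4H-pyran-4-ylidene]-3-hydroxybutan-2-one
Product: 10 (4Z)-4-(2,3-dioxobutylidene)-6-ethenyl-4H-pyran-3-carbaldehyde
Conditions: Dess-Martin periodinane (2.5 equiv), pyridine, CH2Cl2, 0 °C → rt
Reagents that add atoms: none
Why: The periodinane oxidises the primary alcohol to the vinylogous formate aldehyde (C8) and the α-ketol to the 1,2-diketone (C6/C7) in one buffered, non-aqueous Dess-Martin oxidation, without over-oxidation or C–C cleavage.

**Step 7**
Reactants: 10 (4Z)-4-(2,3-dioxobutylidene)-6-ethenyl-4H-pyran-3-carbaldehyde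
Product: 11 (7S)-3-ethenyl-7-hydroxy-7-methyl-6H-isochromene-6,8(7H)-dione
Conditions: (5aS,10bR)-2-(pentafluorophenyl)-5a,10b-dihydro-4H,6H-indeno[2,1-b][1,2,4]triazolo[4,3-d][1,4]oxazin-2-ium tetrafluoroborate (15 mol %), i-Pr2NEt (15 mol %), toluene, rt, argon
Reagents that add atoms: none
Why: The triazolylidene freed by the amine adds to the C8 aldehyde, proton transfer gives the Breslow enaminol (an acyl anion equivalent), this adds to the C7 carbonyl of the pendant dione, and loss of the carbene from the alkoxide leaves the tertiary acyloin; this is the intramolecular crossed aldehyde-ketone benzoin reaction, which chiral triazolium salts are known to run enantioselectively. The carbocycle (C8, C8a, C4a, C5, C6, C7) closes in a 6-exo-trig mode, which is possible because rotation about the push-pull C4a=C5 bond brings the dione next to the formyl group. C7 is the only new stereocentre and, the substrate being achiral, it is set by the catalyst alone: the aminoindanol backbone blocks one face of the enaminol, and the ketone is expected to approach with its oxygen hydrogen-bonded to the enol OH and its small methyl flank toward the N-aryl group, which should give (S)-11 with the (5aS,10bR) salt (the sense has to be confirmed on the first run, and the antipodal salt is at hand if it is reversed). The step needs the aldehyde and not a ketone to become the nucleophile (only the aldehyde adduct has the C–H required to form the enaminol), C7 and not C6 as acceptor (C6 is a vinylogous ester carbonyl and would give a five-membered ring), and acyl-anion instead of β-carbon reactivity of the enal-type intermediate (the electron-poor N-pentafluorophenyl catalyst favours the former, and the β-carbon C1 is an oxygen-bearing ring carbon). Catalytic, mild base keeps the enolisable methyl diketone and the α-ketol product away from aldol and ketol-shift side reactions.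

**Step 8**
Reactants: 11 (7S)-3-ethenyl-7-hydroxy-7-methyl-6H-isochromene-6,8(7H)-dione; 12 (2Z)-but-2-ene-1,4-diyl diacetate
Product: 13 (2E)-3-[(7S)-7-hydroxy-7-methyl-6,8-dioxo-7,8-dihydro-6H-isochromen-3-yl]prop-2-en-1-yl acetate
Conditions: 12 (5 equiv), second-generation Hoveyda-Grubbs catalyst RuCl2(H2IMes)(=CH-C6H4-2-OiPr) (10 mol %), CH2Cl2, 40 °C
Reagents that add atoms: none
Why: Olefin cross-metathesis between the only monosubstituted alkene of 11 and an excess of the reactive symmetrical allylic diacetate should give the conjugated, thermodynamically preferred E alkene, the trisubstituted ring alkenes being inert to the ruthenium alkylidene and C7 being untouched.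

**Step 9**
Reactants: 14 orsellinic acid
Product: 15 tert-butyldimethylsilyl 2,4-bis[(tert-butyldimethylsilyl)oxy]-6-methylbenzoate
Conditions: TBSCl (3.5 equiv), imidazole, DMF, rt
Reagents that add atoms: tert-butyldimethylsilyl chloride, CC(C)(C)[Si](C)(C)Cl
Why: Exhaustive silylation with imidazole as base and catalyst covers both phenols and the acid at room temperature, which avoids the heat that would decarboxylate orsellinic acid (silyl ether and silyl ester formation).

**Step 10**
Reactants: 15 tert-butyldimethylsilyl 2,4-bis[(tert-butyldimethylsilyl)oxy]-6-methylbenzoate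
Product: 16 2,4-bis[(tert-butyldimethylsilyl)oxy]-6-methylbenzoyl chloride
Conditions: (COCl)2, DMF (cat.), CH2Cl2, 0 °C → rt
Reagents that add atoms: oxalyl chloride, O=C(Cl)C(=O)Cl
Why: The chloroiminium species from oxalyl chloride and DMF converts a silyl ester directly into the acid chloride under neutral conditions with loss of the silyl chloride, leaving the two aryl silyl ethers intact (acid chloride formation from a silyl ester).

**Step 11**
Reactants: 13 (2E)-3-[(7S)-7-hydroxy-7-methyl-6,8-dioxo-7,8-dihydro-6H-isochromen-3-yl]prop-2-en-1-yl acetate; 16 2,4-bis[(tert-butyldimethylsilyl)oxy]-6-methylbenzoyl chloride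
Product: 17 (7S)-3-[(1E)-3-(acetyloxy)prop-1-en-1-yl]-7-methyl-6,8-dioxo-7,8-dihydro-6H-isochromen-7-yl 2,4-bis[(tert-butyldimethylsilyl)oxy]-6-methylbenzoate
Conditions: 16 (2 equiv), Et3N, 4-(dimethylamino)pyridine (1 equiv), CH2Cl2, 0 °C → rt
Reagents that add atoms: none
Why: Acylation of the acidic tertiary α-ketol hydroxyl by nucleophilic catalysis (acylpyridinium ion) should proceed because the electron-rich aroyl chloride is readily activated, the tertiary amines do not open the pyran ring, and the quaternary C7 cannot epimerise (esterification with an acid chloride).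

**Step 12**
Reactants: 17 (7S)-3-[(1E)-3-(acetyloxy)prop-1-en-1-yl]-7-methyl-6,8-dioxo-7,8-dihydro-6H-isochromen-7-yl 2,4-bis[(tert-butyldimethylsilyl)oxy]-6-methylbenzoate
Product: 18 (7S)-3-[(1E)-3-(acetyloxy)prop-1-en-1-yl]-7-methyl-6,8-dioxo-7,8-dihydro-6H-isochromen-7-yl 2,4-dihydroxy-6-methylbenzoate (target)
Conditions: HF·pyridine, pyridine, THF, 0 °C
Reagents that add atoms: none
Why: Buffered fluoride cleaves the two labile aryl silyl ethers (desilylation) and is neither basic nor nucleophilic enough to touch the allylic acetate, the hindered aryl ester or the pyran ring.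

**Compound list**

1 | 2-(chloromethyl)-5-hydroxy-4H-pyran-4-one (chlorokojic acid) | O=C1C=C(CCl)OC=C1O | starting material
2 | 6-(chloromethyl)-4-oxo-4H-pyran-3-yl trifluoromethanesulfonate | O=C1C=C(CCl)OC=C1OS(=O)(=O)C(F)(F)F | intermediate
3 | {[4-oxo-5-(trifluoromethanesulfonyloxy)-4H-pyran-2-yl]methyl}triphenylphosphonium chloride | O=C1C=C(C[P+](c2ccccc2)(c2ccccc2)c2ccccc2)OC=C1OS(=O)(=O)C(F)(F)F.[Cl-] | intermediate
4 | 4-oxo-6-[(triphenylphosphoranylidene)methyl]-4H-pyran-3-yl trifluoromethanesulfonate (ylide, not isolated) | O=C1C=C(C=P(c2ccccc2)(c2ccccc2)c2ccccc2)OC=C1OS(=O)(=O)C(F)(F)F | intermediate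
5 | 6-ethenyl-4-oxo-4H-pyran-3-yl trifluoromethanesulfonate | C=CC1=CC(=O)C(OS(=O)(=O)C(F)(F)F)=CO1 | intermediate
6 | 2-ethenyl-5-(hydroxymethyl)-4H-pyran-4-one | C=CC1=CC(=O)C(CO)=CO1 | intermediate
7 | but-3-yn-2-ol (racemic) | CC(O)C#C | starting material
8 | 2-ethenyl-4-(3-hydroxybut-1-yn-1-yl)-5-(hydroxymethyl)-4H-pyran-4-ol (diastereomer mixture, not isolated) | C=CC1=CC(O)(C#CC(C)O)C(CO)=CO1 | intermediate
9 | (1Z)-1-[2-ethenyl-5-(hydroxymethyl)-4H-pyran-4-ylidene]-3-hydroxybutan-2-one (racemic at the carbinol) | C=CC1=C/C(=C/C(=O)C(C)O)C(CO)=CO1 | intermediate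
10 | (4Z)-4-(2,3-dioxobutylidene)-6-ethenyl-4H-pyran-3-carbaldehyde | C=CC1=C/C(=C/C(=O)C(C)=O)C(C=O)=CO1 | intermediate
11 | (7S)-3-ethenyl-7-hydroxy-7-methyl-6H-isochromene-6,8(7H)-dione | C=CC1=CC2=CC(=O)[C@](C)(O)C(=O)C2=CO1 | intermediate
12 | (2Z)-but-2-ene-1,4-diyl diacetate | CC(=O)OC/C=C\COC(C)=O | starting material
13 | (2E)-3-[(7S)-7-hydroxy-7-methyl-6,8-dioxo-7,8-dihydro-6H-isochromen-3-yl]prop-2-en-1-yl acetate | CC(=O)OC/C=C/C1=CC2=CC(=O)[C@](C)(O)C(=O)C2=CO1 | intermediate
14 | orsellinic acid, 2,4-dihydroxy-6-methylbenzoic acid | Cc1cc(O)cc(O)c1C(=O)O | starting material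
15 | tert-butyldimethylsilyl 2,4-bis[(tert-butyldimethylsilyl)oxy]-6-methylbenzoate | Cc1cc(O[Si](C)(C)C(C)(C)C)cc(O[Si](C)(C)C(C)(C)C)c1C(=O)O[Si](C)(C)C(C)(C)C | intermediate
16 | 2,4-bis[(tert-butyldimethylsilyl)oxy]-6-methylbenzoyl chloride | Cc1cc(O[Si](C)(C)C(C)(C)C)cc(O[Si](C)(C)C(C)(C)C)c1C(Cl)=O | intermediate
17 | (7S)-3-[(1E)-3-(acetyloxy)prop-1-en-1-yl]-7-methyl-6,8-dioxo-7,8-dihydro-6H-isochromen-7-yl 2,4-bis[(tert-butyldimethylsilyl)oxy]-6-methylbenzoate | CC(=O)OC/C=C/C1=CC2=CC(=O)[C@](C)(OC(=O)c3c(C)cc(O[Si](C)(C)C(C)(C)C)cc3O[Si](C)(C)C(C)(C)C)C(=O)C2=CO1 | intermediate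
18 | (7S)-3-[(1E)-3-(acetyloxy)prop-1-en-1-yl]-7-methyl-6,8-dioxo-7,8-dihydro-6H-isochromen-7-yl 2,4-dihydroxy-6-methylbenzoate | CC(=O)OC/C=C/C1=CC2=CC(=O)[C@](C)(OC(=O)c3c(C)cc(O)cc3O)C(=O)C2=CO1 | target

**Step count**

Total: 12 steps. Longest linear sequence: 10 steps (steps 1–8, 11, 12, from chlorokojic acid); steps 9 and 10 form the two-step acid chloride branch.

**Steps most likely to fail**

Step 7. The risk is poor facial selectivity at the C7 carbonyl, because the methyl and the vinylogous acyl flank may not be told apart well enough, or erosion of selectivity through reversible carbene-catalysed retro-benzoin. The fallback sets out from 10 and rejoins the route at 11. The ring closure is run with an achiral carbene (2-(pentafluorophenyl)-6,7-dihydro-5H-pyrrolo[2,1-c][1,2,4]triazol-2-ium tetrafluoroborate, i-Pr2NEt, toluene) to give racemic 3-ethenyl-7-hydroxy-7-methyl-6H-isochromene-6,8(7H)-dione F1. The enantiomers are then separated by preparative chromatography on a chiral stationary phase (supercritical CO2/alcohol, amylose carbamate column). The (7S) enantiomer is 11, and the (7R)-3-ethenyl-7-hydroxy-7-methyl-6H-isochromene-6,8(7H)-dione F2 is set aside.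

Step 5. The risk is conjugate or 1,6-addition of the acetylide to the vinylpyranone in place of carbonyl addition, or ring opening of the α-unsubstituted alkynylpyrylium ion by water before the alkyne is hydrated. The fallback sets out from 6 and rejoins the route at 9; it makes C4a=C5 by C-acylation of a methylenepyran. MeMgBr (2.2 equiv, THF, 0 °C) adds to the carbonyl of 6, and HBF4·OEt2 dehydrates the carbinol to 2-ethenyl-5-(hydroxymethyl)-4-methylpyrylium tetrafluoroborate F3. Et3N in CH2Cl2 deprotonates the methyl group to the 4-methylene-4H-pyran, which racemic 2-acetoxypropanoyl chloride acylates at the exocyclic carbon, and at the primary hydroxyl as well. This gives [(4Z)-4-[3-(acetyloxy)-2-oxobutylidene]-6-ethenyl-4H-pyran-3-yl]methyl 2-(acetyloxy)propanoate F4. K2CO3 in MeOH then cleaves the acetate and the 2-acetoxypropanoate ester and returns diol 9.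

Step 11. The risk is failure of the acylation, because a tertiary carbinol flanked by two carbonyl groups meets a di-ortho-substituted aroyl chloride, with base-induced α-ketol shift of 13 taking over during a slow reaction. The fallback sets out from 13 (with 14) and rejoins the route at 18; it replaces the acid chloride by an unhindered ketene generated without base. Orsellinic acid 14 is converted (acetone, (CF3CO)2O, CF3CO2H) into the acetonide 7-hydroxy-2,2,5-trimethyl-4H-1,3-benzodioxin-4-one F5, which is silylated (TBSCl, imidazole, DMF) to 7-[(tert-butyldimethylsilyl)oxy]-2,2,5-trimethyl-4H-1,3-benzodioxin-4-one F6. Irradiation of F6 (300 nm, CH2Cl2) in the presence of 13 expels acetone and forms the ortho-quinone ketene, which the C7 hydroxyl captures. The product is (7S)-3-[(1E)-3-(acetyloxy)prop-1-en-1-yl]-7-methyl-6,8-dioxo-7,8-dihydro-6H-isochromen-7-yl 4-[(tert-butyldimethylsilyl)oxy]-2-hydroxy-6-methylbenzoate F7, with the ortho phenol already free. HF·pyridine then removes the remaining silyl ether and gives 18.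

**Further compounds**

F1 | step 7 | racemic 3-ethenyl-7-hydroxy-7-methyl-6H-isochromene-6,8(7H)-dione | C=CC1=CC2=CC(=O)C(C)(O)C(=O)C2=CO1
F2 | step 7 | (7R)-3-ethenyl-7-hydroxy-7-methyl-6H-isochromene-6,8(7H)-dione | C=CC1=CC2=CC(=O)[C@@](C)(O)C(=O)C2=CO1
F3 | step 5 | 2-ethenyl-5-(hydroxymethyl)-4-methylpyrylium tetrafluoroborate | C=Cc1cc(C)c(CO)c[o+]1.F[B-](F)(F)F
F4 | step 5 | [(4Z)-4-[3-(acetyloxy)-2-oxobutylidene]-6-ethenyl-4H-pyran-3-yl]methyl 2-(acetyloxy)propanoate | C=CC1=C/C(=C/C(=O)C(C)OC(C)=O)C(COC(=O)C(C)OC(C)=O)=CO1
F5 | step 11 | 7-hydroxy-2,2,5-trimethyl-4H-1,3-benzodioxin-4-one | Cc1cc(O)cc2c1C(=O)OC(C)(C)O2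
F6 | step 11 | 7-[(tert-butyldimethylsilyl)oxy]-2,2,5-trimethyl-4H-1,3-benzodioxin-4-one | Cc1cc(O[Si](C)(C)C(C)(C)C)cc2c1C(=O)OC(C)(C)O2
F7 | step 11 | (7S)-3-[(1E)-3-(acetyloxy)prop-1-en-1-yl]-7-methyl-6,8-dioxo-7,8-dihydro-6H-isochromen-7-yl 4-[(tert-butyldimethylsilyl)oxy]-2-hydroxy-6-methylbenzoate | CC(=O)OC/C=C/C1=CC2=CC(=O)[C@](C)(OC(=O)c3c(C)cc(O[Si](C)(C)C(C)(C)C)cc3O)C(=O)C2=CO1
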